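**Retrosynthetic overview**
1. The target comes from one acidic global deprotection of a (2S)-2-aryl-4-silyloxy-2H-chromene, which is the enol silane of the fully protected flavanone.
2. The key disconnection is C2–C1'. A 4-silyloxybenzopyrylium ion (rings A and C) is joined to an arylzinc (ring B) under a chiral nickel catalyst. This is the new step, and it sets the only stereocentre.
3. Rings A and C: 5,7-bis(silyloxy)-8-prenylchromone is made from commercial 5,7-dihydroxychromone by O5-prenylation and a para-Claisen–Cope shift to C8.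
4. Ring B: the arylzinc is made from commercial 4-bromo-2-methoxyphenol by MOM protection, then deprotonation and prenylation of the C–H between Br and OMe.
5. Ring order: no ring is built. Rings A, B and C are bought, and ring C goes from pyranone through pyrylium to dihydropyranone in the last two steps.

Assumption: the facial sense of the new nickel step cannot be predicted, so the route is written with the ligand antipode that gives (2S); this is fixed in a first run by circular dichroism of the final flavanone (positive band near 330 nm and negative band near 290 nm for 2S). Abbreviations: prenyl = 3-methylbut-2-enyl, TBS = tert-butyldimethylsilyl, MOM = methoxymethyl.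

**Step 1**
Reactants: 1 5,7-dihydroxy-4H-chromen-4-one
Product: 2 7-(tert-butyldimethylsilyloxy)-5-hydroxy-4H-chromen-4-one
Conditions: TBSCl (1.05 equiv), imidazole (2 equiv), DMF, 0 °C to rt
Reagents that add atoms: tert-butyldimethylsilyl chloride (TBSCl), CC(C)(C)[Si](C)(C)Cl
Why: Chemoselective O-silylation, because the 5-OH is held in a strong hydrogen bond to the C4 carbonyl and one equivalent of TBSCl reacts only at the free, more acidic 7-OH.

**Step 2**
Reactants: 2 7-(tert-butyldimethylsilyloxy)-5-hydroxy-4H-chromen-4-one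
Product: 3 7-(tert-butyldimethylsilyloxy)-5-(3-methylbut-2-enyloxy)-4H-chromen-4-one
Conditions: 3-methylbut-2-en-1-ol (1.5 equiv), PPh3, DIAD, THF, 0 °C to rt
Reagents that add atoms: 3-methylbut-2-en-1-ol (prenol), CC(C)=CCO
Why: Mitsunobu etherification alkylates the chelated phenol at oxygen under neutral conditions by SN2 attack on the activated primary allylic alcohol, which avoids the carbonate bases that would cleave the aryl silyl ether.

**Step 3**
Reactants: 3 7-(tert-butyldimethylsilyloxy)-5-(3-methylbut-2-enyloxy)-4H-chromen-4-one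
Product: 6 7-(tert-butyldimethylsilyloxy)-5-hydroxy-8-(3-methylbut-2-enyl)-4H-chromen-4-one, via ortho-dienone 4 (not isolated), via para-dienone 5 (not isolated)
Conditions: Eu(fod)3 (10 mol %), PhCl, 90 °C, 24 h
Reagents that add atoms: none
Why: Tandem aromatic Claisen/Cope (para-Claisen) rearrangement, in which europium chelated between O4 and O5 speeds the [3,3] shift from O5 to C6 (reverse prenyl) and a second [3,3] shift carries the group to C8, para to O5, restoring the normal prenyl group before tautomerisation; this course is well precedented for 5-O-prenyl flavonoids.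

**Step 4**
Reactants: 6 7-(tert-butyldimethylsilyloxy)-5-hydroxy-8-(3-methylbut-2-enyl)-4H-chromen-4-one
Product: 7 5,7-bis(tert-butyldimethylsilyloxy)-8-(3-methylbut-2-enyl)-4H-chromen-4-one
Conditions: TBSOTf (1.3 equiv), 2,6-lutidine (2 equiv), CH2Cl2, 0 °C; aq NaHCO3
Reagents that add atoms: tert-butyldimethylsilyl trifluoromethanesulfonate (TBSOTf), CC(C)(C)[Si](C)(C)OS(=O)(=O)C(F)(F)F
Why: Silyl triflate silylation overcomes the hydrogen bond of the chelated 5-OH, and any O4-silylated pyrylium formed from excess reagent reverts to the chromone on bicarbonate work-up.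

**Step 5**
Reactants: 8 4-bromo-2-methoxyphenol
Product: 9 4-bromo-2-methoxy-1-(methoxymethoxy)benzene
Conditions: MOMCl (1.3 equiv), i-Pr2NEt (1.5 equiv), CH2Cl2, 0 °C to rt
Reagents that add atoms: chloromethyl methyl ether (MOMCl), COCCl
Why: Standard O-alkylation of a phenol (MOM protection) gives an acetal that does not migrate and that tolerates lithium amides, organolithiums and organozincs.

**Step 6**
Reactants: 9 4-bromo-2-methoxy-1-(methoxymethoxy)benzene
Product: 12 1-bromo-3-methoxy-4-(methoxymethoxy)-2-(3-methylbut-2-enyl)benzene, via bromoaryllithium 10 (not isolated), via arylcopper 11 (not isolated)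
Conditions: LiN(i-Pr)2 (1.15 equiv), THF, −78 °C, 45 min; CuBr·SMe2 (1.2 equiv), −78 °C; prenyl bromide (1.5 equiv), −78 to −20 °C
Reagents that add atoms: 1-bromo-3-methylbut-2-ene (prenyl bromide), CC(C)=CCBr
Why: Directed ortho-metalation, in which the C–H flanked by Br and OMe is the only one acidic enough for a lithium amide (no alkyllithium is used, so neither Br/Li exchange nor MOM-directed lithiation occurs), transmetalation to copper at −78 °C stops loss of LiBr to the aryne, and the doubly ortho-substituted arylcopper attacks prenyl bromide at its unhindered CH2 end (SN2 allylation).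

**Step 7**
Reactants: 7 5,7-bis(tert-butyldimethylsilyloxy)-8-(3-methylbut-2-enyl)-4H-chromen-4-one; 12 1-bromo-3-methoxy-4-(methoxymethoxy)-2-(3-methylbut-2-enyl)benzene (1.5 equiv)
Product: 16 (2S)-4,5,7-tris(tert-butyldimethylsilyloxy)-2-[3-methoxy-4-(methoxymethoxy)-2-(3-methylbut-2-enyl)phenyl]-8-(3-methylbut-2-enyl)-2H-chromene, via prenylaryllithium 13 (not isolated), via arylzinc bromide 14 (not isolated), via benzopyrylium triflate 15 (not isolated)
Conditions: (a) 12, t-BuLi (2.0 equiv), Et2O, −78 °C; ZnBr2 (1.1 equiv), THF, −78 to 0 °C; (b) 7, TBSOTf (1.0 equiv), PhMe, 0 °C to rt; (c) Ni(cod)2 (10 mol %), L1 = 3,3'-diphenyl-H8-BINOL N,N-diisopropylphosphoramidite (22 mol %), PhMe/THF, −40 °C, dark, 24 h; aq NaHCO3, short Et3N-deactivated SiO2 plug, used at once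
Reagents that add atoms: tert-butyldimethylsilyl trifluoromethanesulfonate (TBSOTf), CC(C)(C)[Si](C)(C)OS(=O)(=O)C(F)(F)F
Why: Proposed new method: nickel-catalysed enantioselective arylation of a 4-silyloxy-1-benzopyrylium ion with an arylzinc halide; O-silylation turns the electron-rich, poorly electrophilic chromone into the planar cation 15, which zerovalent nickel bearing the chiral phosphoramidite captures at C2 to give a cationic η3-(2H-chromenyl) complex of divalent nickel (reversibly, so the two facial isomers equilibrate); transmetalation from 14 and inner-sphere reductive elimination at the open C2 terminus (C4 is fully substituted and flanked by two silyloxy groups) then form the C2–C1' bond on the ligand-selected face and set (2S), and the product leaves as an enol silane that cannot racemise by the retro-oxa-Michael path open to a metal enolate; the uncatalysed racemic addition is held back by the three oxygen donors that stabilise 15, by the ortho-prenyl hindrance of 14 and by the low temperature; the closest known reaction types are the nickel/phosphoramidite-catalysed enantioselective arylation of N-acylpyridinium ions with arylzinc halides, the nickel-catalysed coupling of 2-alkoxy-2H-chromene acetals with arylboronic acids, and the copper-catalysed enantioselective alkynylation of silyloxybenzopyrylium ions.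

**Step 8**
Reactants: 16 (2S)-4,5,7-tris(tert-butyldimethylsilyloxy)-2-[3-methoxy-4-(methoxymethoxy)-2-(3-methylbut-2-enyl)phenyl]-8-(3-methylbut-2-enyl)-2H-chromene
Product: 17 (2S)-5,7-dihydroxy-2-[4-hydroxy-3-methoxy-2-(3-methylbut-2-enyl)phenyl]-8-(3-methylbut-2-enyl)chroman-4-one
Conditions: 3 M aq HCl, MeOH/THF, 40 °C, 3 h; work-up kept below pH 6
Reagents that add atoms: none
Why: Acid solvolysis, in which fast C3 protonation of the electron-rich enol silane gives the ketone and the two aryl TBS ethers and the MOM acetal fall under the HCl/MeOH conditions routinely used on prenylated flavanones; C2 is untouched because no base is present to trigger retro-oxa-Michael ring opening.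

**Compound list**
1 | 5,7-dihydroxy-4H-chromen-4-one | O=c1ccoc2cc(O)cc(O)c12 | starting material
2 | 7-(tert-butyldimethylsilyloxy)-5-hydroxy-4H-chromen-4-one | O=c1ccoc2cc(O[Si](C)(C)C(C)(C)C)cc(O)c12 | intermediate
3 | 7-(tert-butyldimethylsilyloxy)-5-(3-methylbut-2-enyloxy)-4H-chromen-4-one | O=c1ccoc2cc(O[Si](C)(C)C(C)(C)C)cc(OCC=C(C)C)c12 | intermediate
4 | ortho-dienone, 7-(tert-butyldimethylsilyloxy)-6-(2-methylbut-3-en-2-yl)-6H-chromene-4,5-dione, racemic at C6, formed in the flask | O=C1C=COC2=C1C(=O)C(C(C)(C)C=C)C(O[Si](C)(C)C(C)(C)C)=C2 | intermediate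
5 | para-dienone, 7-(tert-butyldimethylsilyloxy)-8-(3-methylbut-2-enyl)-8H-chromene-4,5-dione, racemic at C8, formed in the flask | O=C1C=COC2=C1C(=O)C=C(O[Si](C)(C)C(C)(C)C)C2CC=C(C)C | intermediate
6 | 7-(tert-butyldimethylsilyloxy)-5-hydroxy-8-(3-methylbut-2-enyl)-4H-chromen-4-one | O=c1ccoc2c(CC=C(C)C)c(O[Si](C)(C)C(C)(C)C)cc(O)c12 | intermediate
7 | 5,7-bis(tert-butyldimethylsilyloxy)-8-(3-methylbut-2-enyl)-4H-chromen-4-one | O=c1ccoc2c(CC=C(C)C)c(O[Si](C)(C)C(C)(C)C)cc(O[Si](C)(C)C(C)(C)C)c12 | intermediate
8 | 4-bromo-2-methoxyphenol | COc1cc(Br)ccc1O | starting material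
9 | 4-bromo-2-methoxy-1-(methoxymethoxy)benzene | COCOc1ccc(Br)cc1OC | intermediate
10 | 6-bromo-2-methoxy-3-(methoxymethoxy)phenyllithium, formed in the flask | [Li]c1c(Br)ccc(OCOC)c1OC | intermediate
11 | 6-bromo-2-methoxy-3-(methoxymethoxy)phenylcopper, formed in the flask | [Cu]c1c(Br)ccc(OCOC)c1OC | intermediate
12 | 1-bromo-3-methoxy-4-(methoxymethoxy)-2-(3-methylbut-2-enyl)benzene | COc1c(OCOC)ccc(Br)c1CC=C(C)C | intermediate
13 | 3-methoxy-4-(methoxymethoxy)-2-(3-methylbut-2-enyl)phenyllithium, formed in the flask | [Li]c1ccc(OCOC)c(OC)c1CC=C(C)C | intermediate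
14 | 3-methoxy-4-(methoxymethoxy)-2-(3-methylbut-2-enyl)phenylzinc bromide, formed in the flask | Br[Zn]c1ccc(OCOC)c(OC)c1CC=C(C)C | intermediate
15 | 4,5,7-tris(tert-butyldimethylsilyloxy)-8-(3-methylbut-2-enyl)chromenylium triflate, formed in the flask | CC(C)=CCc1c(O[Si](C)(C)C(C)(C)C)cc(O[Si](C)(C)C(C)(C)C)c2c(O[Si](C)(C)C(C)(C)C)cc[o+]c12.[O-]S(=O)(=O)C(F)(F)F | intermediate
16 | (2S)-4,5,7-tris(tert-butyldimethylsilyloxy)-2-[3-methoxy-4-(methoxymethoxy)-2-(3-methylbut-2-enyl)phenyl]-8-(3-methylbut-2-enyl)-2H-chromene | COc1c(OCOC)ccc([C@@H]2C=C(O[Si](C)(C)C(C)(C)C)c3c(O[Si](C)(C)C(C)(C)C)cc(O[Si](C)(C)C(C)(C)C)c(CC=C(C)C)c3O2)c1CC=C(C)C | intermediate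
17 | (2S)-5,7-dihydroxy-2-[4-hydroxy-3-methoxy-2-(3-methylbut-2-enyl)phenyl]-8-(3-methylbut-2-enyl)chroman-4-one | COc1c(O)ccc([C@@H]2CC(=O)c3c(O)cc(O)c(CC=C(C)C)c3O2)c1CC=C(C)C | target

**Total step count:** 8. **Longest linear sequence:** 6 (steps 1, 2, 3, 4, 7, 8).

**Three steps most likely to fail**

Step 7 (the new step). It may give low ee through direct racemic addition of 14 to 15. It may lose material through one-electron reduction of 15 by zerovalent nickel, which leads to dimers. It may also stall because the ortho-prenyl arylzinc transmetalates slowly. The fallback is known chemistry: the rhodium-catalysed asymmetric 1,4-addition of an arylboronic acid to a neutral chromone. It sets out from 12 (partner 7) and comes back to the route at 17. Compound 12 is turned into 13 as in step 7 and quenched with B(Oi-Pr)3, then aqueous NH4Cl, to give [3-methoxy-4-(methoxymethoxy)-2-(3-methylbut-2-enyl)phenyl]boronic acid F1. This acid (2 equiv) is added to 7 with [RhCl(C2H4)2]2 (3 mol %) and an electron-poor MeO-BIPHEP-type bisphosphine (the antipode that gives 2S) in toluene/water at 40 °C without strong base. The product is (2S)-5,7-bis(tert-butyldimethylsilyloxy)-2-[3-methoxy-4-(methoxymethoxy)-2-(3-methylbut-2-enyl)phenyl]-8-(3-methylbut-2-enyl)chroman-4-one F2, and the conditions of step 8 turn it into 17.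

Step 3. Dienone 4 may enolise to the 6-(1,1-dimethylallyl) phenol instead of undergoing the Cope shift, or the Lewis acid may simply cleave the prenyl ether. The fallback replaces the sigmatropic shift by electrophilic halogenation and cross-coupling. It sets out from 2 and comes back at 7. Compound 2 is silylated on O5 (TBSOTf, 2,6-lutidine, CH2Cl2, 0 °C) to 5,7-bis(tert-butyldimethylsilyloxy)-4H-chromen-4-one F3. NIS in DMF at rt iodinates ring A at C8, because C6 is walled in by two silyloxy groups, and gives 5,7-bis(tert-butyldimethylsilyloxy)-8-iodo-4H-chromen-4-one F4. Stille coupling with tributyl(3-methylbut-2-enyl)stannane (Pd(PPh3)4, DMF, 80 °C) then gives 7.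

Step 6. Aryllithium 10 carries an ortho bromine, so it may lose LiBr to the aryne or undergo halogen scrambling before copper arrives, and the allylation may leak to the branched isomer. The fallback delivers the prenyl group by a [3,3] shift from the neighbouring oxygen instead of by deprotonation. It sets out from 9 and comes back at 12. The aryl methyl ether of 9 is cleaved with NaSEt in DMF at 110 °C, which leaves the MOM acetal and the bromide in place, to give 5-bromo-2-(methoxymethoxy)phenol F5. O-alkylation with tert-butyl 2-methylbut-3-en-2-yl carbonate, catalysed by Pd(PPh3)4 in THF at 0 °C to rt, gives 4-bromo-1-(methoxymethoxy)-2-(2-methylbut-3-en-2-yloxy)benzene F6. Heating in toluene at 120 °C (sealed tube) drives the aromatic Claisen rearrangement to the only free ortho position, giving 3-bromo-6-(methoxymethoxy)-2-(3-methylbut-2-enyl)phenol F7 with a linear prenyl group. MeI and K2CO3 in acetone put the methyl group back and give 12.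

**Further compounds**
F1 | step 7 | [3-methoxy-4-(methoxymethoxy)-2-(3-methylbut-2-enyl)phenyl]boronic acid | COc1c(OCOC)ccc(B(O)O)c1CC=C(C)C
F2 | step 7 | (2S)-5,7-bis(tert-butyldimethylsilyloxy)-2-[3-methoxy-4-(methoxymethoxy)-2-(3-methylbut-2-enyl)phenyl]-8-(3-methylbut-2-enyl)chroman-4-one | COc1c(OCOC)ccc([C@@H]2CC(=O)c3c(O[Si](C)(C)C(C)(C)C)cc(O[Si](C)(C)C(C)(C)C)c(CC=C(C)C)c3O2)c1CC=C(C)C
F3 | step 3 | 5,7-bis(tert-butyldimethylsilyloxy)-4H-chromen-4-one | O=c1ccoc2cc(O[Si](C)(C)C(C)(C)C)cc(O[Si](C)(C)C(C)(C)C)c12
F4 | step 3 | 5,7-bis(tert-butyldimethylsilyloxy)-8-iodo-4H-chromen-4-one | O=c1ccoc2c(I)c(O[Si](C)(C)C(C)(C)C)cc(O[Si](C)(C)C(C)(C)C)c12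
F5 | step 6 | 5-bromo-2-(methoxymethoxy)phenol | COCOc1ccc(Br)cc1O
F6 | step 6 | 4-bromo-1-(methoxymethoxy)-2-(2-methylbut-3-en-2-yloxy)benzene | COCOc1ccc(Br)cc1OC(C)(C)C=C
F7 | step 6 | 3-bromo-6-(methoxymethoxy)-2-(3-methylbut-2-enyl)phenol | COCOc1ccc(Br)c(CC=C(C)C)c1O
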